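**Retrosynthetic overview**
1. The C8–C9 and C10–H bonds are cut together: a base-free rhodium-catalysed alkyne hydroacylation (the new step) joins a β,γ-epoxy aldehyde (ring plus C7–C8) to the methyl-capped alkyne of an all-E C14 polyenynal.
2. The polyenynal comes from one Horner–Wadsworth–Emmons reaction of the symmetric C10 trienedial with a but-2-ynylphosphonate.
3. The β,γ-epoxy aldehyde comes from an epoxy carbaldehyde by one-carbon homologation (methylenation, hydroboration–oxidation, oxidation).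
4. The epoxy carbaldehyde comes from Sharpless epoxidation of a cyclohexenylmethanol, itself made from (4R,6R)-actinol by enol triflate carbonylation and reduction.
5. Ring order: the carbocycle (ring A) is bought with actinol and keeps its carbinol centre; the oxirane (ring B) is formed second, at the Sharpless step, before the chain is attached.

Assumption: (4R,6R)-actinol, (2E,4E,6E)-2,7-dimethylocta-2,4,6-trienedial and 1-bromobut-2-yne are taken as commercial; comments use carotenoid numbering (ring C1–C6, chain from C7).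

**Route**

Step 1
Reactants: 1 (4R,6R)-4-hydroxy-2,2,6-trimethylcyclohexan-1-one
Product: 2 (4R,6R)-4-[(tert-butyldimethylsilyl)oxy]-2,2,6-trimethylcyclohexan-1-one
Conditions: TBSCl, imidazole, DMF, rt
Reagents that add atoms: tert-butyldimethylsilyl chloride, CC(C)(C)[Si](C)(C)Cl
Why: Imidazole-promoted silyl ether formation on the only hydroxyl leaves both stereocentres untouched.

Step 2
Reactants: 2 (4R,6R)-4-[(tert-butyldimethylsilyl)oxy]-2,2,6-trimethylcyclohexan-1-one
Product: 4 (4R)-4-[(tert-butyldimethylsilyl)oxy]-2,6,6-trimethylcyclohex-1-en-1-yl trifluoromethanesulfonate, via lithium enolate 3 (not isolated)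
Conditions: LiN(i-Pr)2, THF, −78 °C; then PhNTf2, −78 °C to rt
Reagents that add atoms: lithium diisopropylamide, [Li+].CC(C)[N-]C(C)C (lithium of 3 only); N-phenylbis(trifluoromethanesulfonimide), O=S(=O)(N(c1ccccc1)S(=O)(=O)C(F)(F)F)C(F)(F)F
Why: Only the methine α-carbon is enolisable (the other α-carbon is quaternary), so enolate O-sulfonylation (enol triflate formation) gives one tetrasubstituted triflate; the methyl-bearing stereocentre is erased on purpose and the carbinol centre is untouched.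

Step 3
Reactants: 4 (4R)-4-[(tert-butyldimethylsilyl)oxy]-2,6,6-trimethylcyclohex-1-en-1-yl trifluoromethanesulfonate
Product: 5 methyl (4R)-4-[(tert-butyldimethylsilyl)oxy]-2,6,6-trimethylcyclohex-1-ene-1-carboxylate
Conditions: CO (1 atm), Pd(OAc)2 (5 mol %), PPh3 (10 mol %), Et3N, MeOH–DMF, 60 °C
Reagents that add atoms: carbon monoxide, [C-]#[O+]; methanol, CO
Why: Palladium-catalysed alkoxycarbonylation (oxidative addition of the enol triflate to zerovalent palladium, CO insertion, methanolysis) tolerates the silyl ether.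

Step 4
Reactants: 5 methyl (4R)-4-[(tert-butyldimethylsilyl)oxy]-2,6,6-trimethylcyclohex-1-ene-1-carboxylate
Product: 6 [(4R)-4-[(tert-butyldimethylsilyl)oxy]-2,6,6-trimethylcyclohex-1-en-1-yl]methanol
Conditions: i-Bu2AlH (2.5 equiv), CH2Cl2, −78 °C; aq potassium sodium tartrate work-up
Reagents that add atoms: none
Why: Hydride 1,2-reduction of the conjugated ester gives the allylic alcohol that will direct the epoxidation.

Step 5
Reactants: 6 [(4R)-4-[(tert-butyldimethylsilyl)oxy]-2,6,6-trimethylcyclohex-1-en-1-yl]methanol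
Product: 7 [(1R,4S,6R)-4-[(tert-butyldimethylsilyl)oxy]-2,2,6-trimethyl-7-oxabicyclo[4.1.0]heptan-1-yl]methanol
Conditions: Ti(OiPr)4 (0.3 equiv), D-(−)-diethyl tartrate (0.36 equiv), t-BuOOH (2 equiv), 4 Å MS, CH2Cl2, −20 °C
Reagents that add atoms: tert-butyl hydroperoxide, CC(C)(C)OO
Why: Katsuki–Sharpless asymmetric epoxidation; with D-(−)-diethyl tartrate the titanium-bound peroxide is delivered by reagent control to the alkene face anti to the silyloxy group, which sets both oxirane carbons (1R,6R in 7, that is 6R,5R in carotenoid numbering).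

Step 6
Reactants: 7 [(1R,4S,6R)-4-[(tert-butyldimethylsilyl)oxy]-2,2,6-trimethyl-7-oxabicyclo[4.1.0]heptan-1-yl]methanol
Product: 8 (1S,4S,6R)-4-[(tert-butyldimethylsilyl)oxy]-2,2,6-trimethyl-7-oxabicyclo[4.1.0]heptane-1-carbaldehyde
Conditions: (n-Pr)4N[RuO4] (5 mol %), N-methylmorpholine N-oxide, 4 Å MS, CH2Cl2, rt
Reagents that add atoms: none
Why: Ley–Griffith oxidation is neutral and the aldehyde has no α-hydrogen, so the oxirane centres cannot epimerise (the descriptor at C1 changes only by priority).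

Step 7
Reactants: 8 (1S,4S,6R)-4-[(tert-butyldimethylsilyl)oxy]-2,2,6-trimethyl-7-oxabicyclo[4.1.0]heptane-1-carbaldehyde
Product: 9 (1S,4S,6R)-4-[(tert-butyldimethylsilyl)oxy]-1-ethenyl-2,2,6-trimethyl-7-oxabicyclo[4.1.0]heptane
Conditions: Ph3PCH3Br, KOt-Bu, THF, 0 °C to rt
Reagents that add atoms: methyltriphenylphosphonium bromide, C[P+](c1ccccc1)(c1ccccc1)c1ccccc1.[Br-]
Why: Wittig methylenation of a non-enolisable aldehyde; the hindered oxirane is inert to the unstabilised ylide.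

Step 8
Reactants: 9 (1S,4S,6R)-4-[(tert-butyldimethylsilyl)oxy]-1-ethenyl-2,2,6-trimethyl-7-oxabicyclo[4.1.0]heptane
Product: 11 2-[(1S,4S,6R)-4-[(tert-butyldimethylsilyl)oxy]-2,2,6-trimethyl-7-oxabicyclo[4.1.0]heptan-1-yl]ethan-1-ol, via B-alkyl-9-BBN adduct 10 (not isolated)
Conditions: 9-BBN, THF, 0 °C to rt; then aq NaOH, H2O2, 0 °C
Reagents that add atoms: 9-borabicyclo[3.3.1]nonane, B1C2CCCC1CCC2 (boron of 10 only); hydrogen peroxide, OO
Why: Brown anti-Markovnikov hydroboration–oxidation; the bulky, weakly Lewis acidic borane should add to the terminal carbon without opening the oxirane, and alkaline peroxide replaces boron by hydroxyl.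

Step 9
Reactants: 11 2-[(1S,4S,6R)-4-[(tert-butyldimethylsilyl)oxy]-2,2,6-trimethyl-7-oxabicyclo[4.1.0]heptan-1-yl]ethan-1-ol
Product: 12 2-[(1S,4S,6R)-4-hydroxy-2,2,6-trimethyl-7-oxabicyclo[4.1.0]heptan-1-yl]ethan-1-ol
Conditions: Bu4NF, THF, 0 °C to rt
Reagents that add atoms: none
Why: Fluoride desilylation is done here because the molecule carries no base-sensitive carbonyl yet.

Step 10
Reactants: 12 2-[(1S,4S,6R)-4-hydroxy-2,2,6-trimethyl-7-oxabicyclo[4.1.0]heptan-1-yl]ethan-1-ol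
Product: 13 2-[(1S,4S,6R)-4-hydroxy-2,2,6-trimethyl-7-oxabicyclo[4.1.0]heptan-1-yl]acetaldehyde
Conditions: TEMPO (10 mol %), PhI(OAc)2 (1.1 equiv), CH2Cl2, rt; used crude
Reagents that add atoms: none
Why: Oxoammonium (TEMPO) oxidation is selective for the primary alcohol over the ring carbinol and is base-free, so the β,γ-epoxy aldehyde does not undergo β-elimination.

Step 11
Reactants: 14 1-bromobut-2-yne
Product: 15 diethyl (but-2-yn-1-yl)phosphonate
Conditions: P(OEt)3, neat, 130 °C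
Reagents that add atoms: triethyl phosphite, CCOP(OCC)OCC
Why: Michaelis–Arbuzov reaction (SN2 attack of phosphorus at the primary propargylic bromide, then dealkylation by bromide).

Step 12
Reactants: 15 diethyl (but-2-yn-1-yl)phosphonate; 16 (2E,4E,6E)-2,7-dimethylocta-2,4,6-trienedial
Product: 18 (2E,4E,6E,8E)-2,7-dimethyldodeca-2,4,6,8-tetraen-10-ynal, via sodium phosphonate carbanion 17 (not isolated)
Conditions: NaN(SiMe3)2, THF, −78 °C; then cannulated into 16 (2.5 equiv), THF, −78 to 0 °C, dim light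
Reagents that add atoms: sodium bis(trimethylsilyl)amide, [Na+].C[Si](C)(C)[N-][Si](C)(C)C (sodium of 17 only)
Why: Horner–Wadsworth–Emmons olefination; the propargylic phosphonate anion reacts at its α-carbon to give the E-enyne, and inverse addition to excess symmetric dialdehyde limits reaction to one formyl group.

Step 13
Reactants: 13 2-[(1S,4S,6R)-4-hydroxy-2,2,6-trimethyl-7-oxabicyclo[4.1.0]heptan-1-yl]acetaldehyde; 18 (2E,4E,6E,8E)-2,7-dimethyldodeca-2,4,6,8-tetraen-10-ynal (1.2 equiv)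
Product: 19 (2E,4E,6E,8E,10E)-13-[(1S,4S,6R)-4-hydroxy-2,2,6-trimethyl-7-oxabicyclo[4.1.0]heptan-1-yl]-2,7,11-trimethyl-12-oxotrideca-2,4,6,8,10-pentaenal
Conditions: [Rh(nbd)2]BF4 (5 mol %), Cy2PCH2PCy2 (5 mol %), acetone, 40 °C, dark
Reagents that add atoms: none
Why: Proposed new method: oxirane-oxygen-chelation-assisted alkyne hydroacylation, in which cationic monovalent rhodium inserts into the aldehyde C–H of 13 to give a five-membered acyl hydride chelate of trivalent rhodium held by the β-oxirane oxygen (this should suppress decarbonylation and leave the non-chelating polyenal CHO of 18 a spectator), syn hydrometalation of the alkyne puts hydrogen on the alkenyl-bearing carbon and rhodium on the methyl-bearing carbon (as aryl and alkenyl methyl alkynes do), and C–C reductive elimination forms C8–C9 and the 10E enone with no base present to open the β,γ-epoxy ketone; the closest known reaction type is chelation-controlled rhodium-catalysed intermolecular alkyne hydroacylation of β-thioether aldehydes and salicylaldehydes.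

**Compound list**

1 | (4R,6R)-4-hydroxy-2,2,6-trimethylcyclohexan-1-one | C[C@@H]1C[C@@H](O)CC(C)(C)C1=O | starting material
2 | (4R,6R)-4-[(tert-butyldimethylsilyl)oxy]-2,2,6-trimethylcyclohexan-1-one | C[C@@H]1C[C@@H](O[Si](C)(C)C(C)(C)C)CC(C)(C)C1=O | intermediate
3 | lithium (4R)-4-[(tert-butyldimethylsilyl)oxy]-2,6,6-trimethylcyclohex-1-en-1-olate | [Li+].[O-]C1=C(C)C[C@@H](O[Si](C)(C)C(C)(C)C)CC1(C)C | intermediate
4 | (4R)-4-[(tert-butyldimethylsilyl)oxy]-2,6,6-trimethylcyclohex-1-en-1-yl trifluoromethanesulfonate | FC(F)(F)S(=O)(=O)OC1=C(C)C[C@@H](O[Si](C)(C)C(C)(C)C)CC1(C)C | intermediate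
5 | methyl (4R)-4-[(tert-butyldimethylsilyl)oxy]-2,6,6-trimethylcyclohex-1-ene-1-carboxylate | COC(=O)C1=C(C)C[C@@H](O[Si](C)(C)C(C)(C)C)CC1(C)C | intermediate
6 | [(4R)-4-[(tert-butyldimethylsilyl)oxy]-2,6,6-trimethylcyclohex-1-en-1-yl]methanol | OCC1=C(C)C[C@@H](O[Si](C)(C)C(C)(C)C)CC1(C)C | intermediate
7 | [(1R,4S,6R)-4-[(tert-butyldimethylsilyl)oxy]-2,2,6-trimethyl-7-oxabicyclo[4.1.0]heptan-1-yl]methanol | OC[C@@]12O[C@]1(C)C[C@@H](O[Si](C)(C)C(C)(C)C)CC2(C)C | intermediate
8 | (1S,4S,6R)-4-[(tert-butyldimethylsilyl)oxy]-2,2,6-trimethyl-7-oxabicyclo[4.1.0]heptane-1-carbaldehyde | O=C[C@@]12O[C@]1(C)C[C@@H](O[Si](C)(C)C(C)(C)C)CC2(C)C | intermediate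
9 | (1S,4S,6R)-4-[(tert-butyldimethylsilyl)oxy]-1-ethenyl-2,2,6-trimethyl-7-oxabicyclo[4.1.0]heptane | C=C[C@@]12O[C@]1(C)C[C@@H](O[Si](C)(C)C(C)(C)C)CC2(C)C | intermediate
10 | 9-{2-[(1S,4S,6R)-4-[(tert-butyldimethylsilyl)oxy]-2,2,6-trimethyl-7-oxabicyclo[4.1.0]heptan-1-yl]ethyl}-9-borabicyclo[3.3.1]nonane | B1(CC[C@@]23O[C@]2(C)C[C@@H](O[Si](C)(C)C(C)(C)C)CC3(C)C)C2CCCC1CCC2 | intermediate
11 | 2-[(1S,4S,6R)-4-[(tert-butyldimethylsilyl)oxy]-2,2,6-trimethyl-7-oxabicyclo[4.1.0]heptan-1-yl]ethan-1-ol | OCC[C@@]12O[C@]1(C)C[C@@H](O[Si](C)(C)C(C)(C)C)CC2(C)C | intermediate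
12 | 2-[(1S,4S,6R)-4-hydroxy-2,2,6-trimethyl-7-oxabicyclo[4.1.0]heptan-1-yl]ethan-1-ol | OCC[C@@]12O[C@]1(C)C[C@@H](O)CC2(C)C | intermediate
13 | 2-[(1S,4S,6R)-4-hydroxy-2,2,6-trimethyl-7-oxabicyclo[4.1.0]heptan-1-yl]acetaldehyde | O=CC[C@@]12O[C@]1(C)C[C@@H](O)CC2(C)C | intermediate
14 | 1-bromobut-2-yne | CC#CCBr | starting material
15 | diethyl (but-2-yn-1-yl)phosphonate | CC#CCP(=O)(OCC)OCC | intermediate
16 | (2E,4E,6E)-2,7-dimethylocta-2,4,6-trienedial | O=C/C(C)=C/C=C/C=C(\C)C=O | starting material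
17 | sodium 1-(diethoxyphosphoryl)but-2-yn-1-ide | [Na+].CC#C[CH-]P(=O)(OCC)OCC | intermediate
18 | (2E,4E,6E,8E)-2,7-dimethyldodeca-2,4,6,8-tetraen-10-ynal | CC#C/C=C/C(C)=C/C=C/C=C(\C)C=O | intermediate
19 | (2E,4E,6E,8E,10E)-13-[(1S,4S,6R)-4-hydroxy-2,2,6-trimethyl-7-oxabicyclo[4.1.0]heptan-1-yl]-2,7,11-trimethyl-12-oxotrideca-2,4,6,8,10-pentaenal | C\C(C=O)=C/C=C/C=C(C)/C=C/C=C(\C)C(=O)C[C@@]12O[C@]1(C)C[C@@H](O)CC2(C)C | target

**Totals and risk**

Total step count: 13. Longest linear sequence: 11 steps (steps 1–10, then step 13).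

Three steps most likely to fail:

Step 13 (the proposed new step). The oxirane oxygen may chelate too weakly (slow turnover, decarbonylation), the alkyne may insert with the opposite regiochemistry, or the cationic metal may open the oxirane. The fallback uses known chemistry, sets out from 18 and 13, and comes back at 19. Luche reduction of 18 (NaBH4, CeCl3, MeOH, 0 °C) gives (2E,4E,6E,8E)-2,7-dimethyldodeca-2,4,6,8-tetraen-10-yn-1-ol F1. Hydrozirconation with excess Cp2Zr(H)Cl in THF followed by I2 gives (2E,4E,6E,8E,10E)-11-iodo-2,7-dimethyldodeca-2,4,6,8,10-pentaen-1-ol F2, with zirconium and then iodine on the methyl-bearing carbon. Nozaki–Hiyama–Kishi coupling of F2 with 13 (CrCl2, NiCl2 1 mol %, DMSO, rt) gives (2E,4E,6E,8E,10E)-13-[(1S,4S,6R)-4-hydroxy-2,2,6-trimethyl-7-oxabicyclo[4.1.0]heptan-1-yl]-2,7,11-trimethyltrideca-2,4,6,8,10-pentaene-1,12-diol F3 as both C12 epimers. MnO2 in CH2Cl2 then oxidises the two allylic carbinols and leaves the saturated ring carbinol, which gives 19 under neutral conditions.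

Step 8. The borane could reduce or open the vinyl oxirane instead of hydroborating it. The fallback sets out from 8 and comes back at 11. Wittig reaction of 8 with the ylide from (methoxymethyl)triphenylphosphonium chloride and KN(SiMe3)2 in THF gives (1S,4S,6R)-4-[(tert-butyldimethylsilyl)oxy]-1-(2-methoxyethenyl)-2,2,6-trimethyl-7-oxabicyclo[4.1.0]heptane F4 as an E/Z mixture. Hydrolysis with Hg(OAc)2 in THF–H2O and then aq KI, which avoids protic acid, gives 2-[(1S,4S,6R)-4-[(tert-butyldimethylsilyl)oxy]-2,2,6-trimethyl-7-oxabicyclo[4.1.0]heptan-1-yl]acetaldehyde F5. NaBH4 in MeOH at 0 °C reduces F5 to 11.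

Step 12. The propargylic phosphonate anion could give E/Z or allenic mixtures, or olefinate both formyl groups. The fallback sets out from 16 and comes back at 18. Takai olefination of excess 16 (CHI3, CrCl2, THF, 0 °C) gives (2E,4E,6E,8E)-9-iodo-2,7-dimethylnona-2,4,6,8-tetraenal F6. Sonogashira coupling of F6 with propyne (PdCl2(PPh3)2, CuI, Et3N, THF, rt) forms the sp–sp2 bond and gives 18.

**Further compounds**

F1 | step 13 | (2E,4E,6E,8E)-2,7-dimethyldodeca-2,4,6,8-tetraen-10-yn-1-ol | CC#C/C=C/C(C)=C/C=C/C=C(\C)CO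
F2 | step 13 | (2E,4E,6E,8E,10E)-11-iodo-2,7-dimethyldodeca-2,4,6,8,10-pentaen-1-ol | C\C(I)=C/C=C/C(C)=C/C=C/C=C(\C)CO
F3 | step 13 | (2E,4E,6E,8E,10E)-13-[(1S,4S,6R)-4-hydroxy-2,2,6-trimethyl-7-oxabicyclo[4.1.0]heptan-1-yl]-2,7,11-trimethyltrideca-2,4,6,8,10-pentaene-1,12-diol (both C12 epimers) | C\C(CO)=C/C=C/C=C(C)/C=C/C=C(\C)C(O)C[C@@]12O[C@]1(C)C[C@@H](O)CC2(C)C
F4 | step 8 | (1S,4S,6R)-4-[(tert-butyldimethylsilyl)oxy]-1-(2-methoxyethenyl)-2,2,6-trimethyl-7-oxabicyclo[4.1.0]heptane (E/Z mixture) | COC=C[C@@]12O[C@]1(C)C[C@@H](O[Si](C)(C)C(C)(C)C)CC2(C)C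
F5 | step 8 | 2-[(1S,4S,6R)-4-[(tert-butyldimethylsilyl)oxy]-2,2,6-trimethyl-7-oxabicyclo[4.1.0]heptan-1-yl]acetaldehyde | O=CC[C@@]12O[C@]1(C)C[C@@H](O[Si](C)(C)C(C)(C)C)CC2(C)C
F6 | step 12 | (2E,4E,6E,8E)-9-iodo-2,7-dimethylnona-2,4,6,8-tetraenal | I/C=C/C(C)=C/C=C/C=C(\C)C=O
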